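## Retrosynthetic overview

1. Last steps: HF desilylation and SeO2 oxidation of the C14 methyl group of a silyl-protected 14-deoxy macrocycle (germacrane numbering).
2. Key bond C7–C8: the 10-membered ring is closed by a 1-acyloxyalkyl radical (made from a C8 aldehyde and (2R)-2-methylbutanoyl iodide) that adds to C7 of a 3-(ethylsulfonylmethyl)butenolide. Loss of EtSO2 leaves the α-methylene lactone, so the ester on O8, C7 and C8 are installed together.
3. The seco aldehyde comes from a Negishi coupling at C3–C4 of a butenolide vinyl iodide (west) with a homoallylic alkylzinc (east).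
4. West: ring-closing metathesis, after enantioselective vinylation of a (Z)-β-iodo enal made from but-2-yne-1,4-diol. East: Z-selective Wittig reaction of a methyl ketone made from (S)-but-3-ene-1,2-diol.
5. Ring order: butenolide first (metathesis), then the 10-membered carbocycle (radical closure).

Assumption: germacrane numbering is used (C6 lactone carbinol, C7, C8 acyloxy, C9 hydroxy, C14 formyl, C15 hydroxymethyl); the target is read as 6R,7S,8S,9S with a (2R)-2-methylbutanoate, C6 cis to C3 across C4=C5 and C9 cis to C2 across C1=C10.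

## Route

Step 1
Reactants: 1 but-2-yne-1,4-diol
Product: 2 4-[(tert-butyldimethylsilyl)oxy]but-2-yn-1-ol
Conditions: TBSCl (1.0 equiv), imidazole (1.2 equiv), 1 (3 equiv), DMF, 0 to 25 °C
Reagents that add atoms: tert-butyldimethylsilyl chloride, CC(C)(C)[Si](C)(C)Cl
Why: Monosilylation of a symmetrical diol (silyl ether formation); the excess of diol keeps bis-silylation low and washes out with water.

Step 2
Reactants: 2 4-[(tert-butyldimethylsilyl)oxy]but-2-yn-1-ol
Product: 3 (2Z)-4-[(tert-butyldimethylsilyl)oxy]-3-iodobut-2-en-1-ol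
Conditions: NaAlH2(OCH2CH2OMe)2 (1.5 equiv), THF, 0 to 25 °C; then I2 (1.5 equiv), −78 °C
Reagents that add atoms: iodine, II
Why: Alkoxide-directed trans-hydroalumination of the propargylic alcohol puts aluminium on the carbon remote from the free OH and iodinolysis with retention gives the Z vinyl iodide (hydroalumination–iodination), which fixes the C4=C5 geometry (iodine later becomes C3, cis to C6).

Step 3
Reactants: 3 (2Z)-4-[(tert-butyldimethylsilyl)oxy]-3-iodobut-2-en-1-ol
Product: 4 (2Z)-4-[(tert-butyldimethylsilyl)oxy]-3-iodobut-2-enal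
Conditions: MnO2 (15 equiv), CH2Cl2, 25 °C
Reagents that add atoms: none
Why: MnO2 oxidises the primary allylic alcohol to the enal under neutral conditions without Z/E isomerisation (allylic oxidation).

Step 4
Reactants: 4 (2Z)-4-[(tert-butyldimethylsilyl)oxy]-3-iodobut-2-enal; 5 vinylmagnesium bromide (CH2=CHMgBr)
Product: 7 (3S,4Z)-6-[(tert-butyldimethylsilyl)oxy]-5-iodohexa-1,4-dien-3-ol, via divinylzinc 6 (not isolated)
Conditions: 5 (2.4 equiv), ZnCl2 (1.2 equiv), THF, 0 °C; 1,4-dioxane, filter; (−)-MIB (10 mol%), toluene, −30 °C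
Reagents that add atoms: none
Why: Amino-alcohol-catalysed enantioselective addition of an alkenylzinc to an aldehyde; with (−)-MIB the vinyl group adds to the Si face (the sense in which Et2Zn gives the S alcohol from benzaldehyde), which sets the future lactone carbinol C6 (3S here).

Step 5
Reactants: 8 2-(bromomethyl)prop-2-enoic acid; 9 sodium ethanesulfinate (EtSO2Na)
Product: 10 2-[(ethanesulfonyl)methyl]prop-2-enoic acid
Conditions: 9 (1.2 equiv), MeOH, 40 °C; acidic aqueous work-up
Reagents that add atoms: none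
Why: S-alkylation of the sulfinate by the allylic bromide (SN2 or SN2′, both give the same sulfone); the sulfinate is too weak a base to be quenched by the carboxylic acid.

Step 6
Reactants: 7 (3S,4Z)-6-[(tert-butyldimethylsilyl)oxy]-5-iodohexa-1,4-dien-3-ol; 10 2-[(ethanesulfonyl)methyl]prop-2-enoic acid
Product: 11 (3S,4Z)-6-[(tert-butyldimethylsilyl)oxy]-5-iodohexa-1,4-dien-3-yl 2-[(ethanesulfonyl)methyl]prop-2-enoate
Conditions: DCC (1.2 equiv), DMAP (5 mol%), CH2Cl2, −10 to 25 °C
Reagents that add atoms: none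
Why: Steglich esterification (carbodiimide activation, catalytic DMAP) acylates the bis-allylic alcohol under neutral conditions with retention at C6.

Step 7
Reactants: 11 (3S,4Z)-6-[(tert-butyldimethylsilyl)oxy]-5-iodohexa-1,4-dien-3-yl 2-[(ethanesulfonyl)methyl]prop-2-enoate
Product: 12 (5S)-5-[(1Z)-3-[(tert-butyldimethylsilyl)oxy]-2-iodoprop-1-en-1-yl]-3-[(ethanesulfonyl)methyl]furan-2(5H)-one
Conditions: second-generation Grubbs catalyst RuCl2(=CHPh)(PCy3)(H2IMes) (5 mol%), CH2Cl2, 40 °C, 5 mM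
Reagents that add atoms: none
Why: Ring-closing metathesis of the vinyl group onto the 1,1-disubstituted acrylate gives the trisubstituted butenolide and ethene; the trisubstituted vinyl iodide does not take part.

Step 8
Reactants: 13 (2S)-but-3-ene-1,2-diol
Product: 14 (2S)-1,2-bis[(triethylsilyl)oxy]but-3-ene
Conditions: TESCl (2.3 equiv), imidazole (3 equiv), CH2Cl2, 0 °C
Reagents that add atoms: chlorotriethylsilane, CC[Si](Cl)(CC)CC
Why: Silyl ether formation on both hydroxyls; TES is chosen so that the primary ether can later be oxidised directly to the aldehyde.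

Step 9
Reactants: 14 (2S)-1,2-bis[(triethylsilyl)oxy]but-3-ene
Product: 15 (3R)-3,4-bis[(triethylsilyl)oxy]butan-2-one
Conditions: Pd(quinox)Cl2 (5 mol%), AgSbF6 (12 mol%), 70% aq. t-BuOOH (12 equiv), CH2Cl2, 0 to 25 °C
Reagents that add atoms: tert-butyl hydroperoxide, CC(C)(C)OO
Why: Wacker-type oxidation with the Pd(quinox)/t-BuOOH system gives the methyl ketone from protected allylic alcohols with Markovnikov selectivity and without racemising the α-stereocentre (C9; the descriptor changes to R by priority only).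

Step 10
Reactants: 16 3-bromopropan-1-ol
Product: 17 (3-hydroxypropyl)triphenylphosphonium bromide
Conditions: PPh3 (1.0 equiv), MeCN, 80 °C
Reagents that add atoms: triphenylphosphine, c1ccc(cc1)P(c1ccccc1)c1ccccc1
Why: SN2 quaternisation of triphenylphosphine by the primary bromide (phosphonium salt formation).

Step 11
Reactants: 15 (3R)-3,4-bis[(triethylsilyl)oxy]butan-2-one; 17 (3-hydroxypropyl)triphenylphosphonium bromide
Product: 19 (3Z,5S)-4-methyl-5,6-bis[(triethylsilyl)oxy]hex-3-en-1-ol, via oxido ylide 18 (not isolated)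
Conditions: 17 (1.3 equiv), KN(SiMe3)2 (2.05 equiv per 17), THF, −78 to 0 °C; then 15, −78 to 25 °C
Reagents that add atoms: none
Why: Wittig olefination of an α-silyloxy methyl ketone with a non-stabilised ylide is Z-selective (the ylide chain ends cis to the oxygen-bearing carbon), giving C1=C10 with C2 cis to C9; the potassium oxido ylide at −78 °C adds faster than it enolises the ketone, so C9 is kept.

Step 12
Reactants: 19 (3Z,5S)-4-methyl-5,6-bis[(triethylsilyl)oxy]hex-3-en-1-ol
Product: 20 (3Z,5S)-1-iodo-4-methyl-5,6-bis[(triethylsilyl)oxy]hex-3-ene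
Conditions: I2 (1.2 equiv), PPh3 (1.2 equiv), imidazole (1.5 equiv), CH2Cl2, 0 °C, dark
Reagents that add atoms: iodine, II
Why: Appel-type iodination of the primary alcohol by SN2; the imidazole buffer leaves the TES ethers intact.

Step 13
Reactants: 20 (3Z,5S)-1-iodo-4-methyl-5,6-bis[(triethylsilyl)oxy]hex-3-ene; 12 (5S)-5-[(1Z)-3-[(tert-butyldimethylsilyl)oxy]-2-iodoprop-1-en-1-yl]-3-[(ethanesulfonyl)methyl]furan-2(5H)-one
Product: 22 (5R)-5-[(1E,5Z,7S)-2-({[tert-butyl(dimethyl)silyl]oxy}methyl)-6-methyl-7,8-bis[(triethylsilyl)oxy]octa-1,5-dien-1-yl]-3-[(ethanesulfonyl)methyl]furan-2(5H)-one, via alkylzinc iodide 21 (not isolated)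
Conditions: Zn dust (Me3SiCl/1,2-dibromoethane activated), LiCl, THF, 40 °C; then 12, Pd(OAc)2 (3 mol%), SPhos (6 mol%), THF, 25 °C
Reagents that add atoms: none
Why: Zinc insertion into the primary iodide and Negishi sp3–sp2 cross-coupling with the vinyl iodide, which proceeds with retention of alkene geometry (C3 ends cis to C6) and tolerates lactone, sulfone and silyl ethers; the C6 descriptor changes from S to R only because carbon replaces iodine.

Step 14
Reactants: 22 (5R)-5-[(1E,5Z,7S)-2-({[tert-butyl(dimethyl)silyl]oxy}methyl)-6-methyl-7,8-bis[(triethylsilyl)oxy]octa-1,5-dien-1-yl]-3-[(ethanesulfonyl)methyl]furan-2(5H)-one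
Product: 23 (5R)-5-[(1E,5Z,7S)-2-({[tert-butyl(dimethyl)silyl]oxy}methyl)-6-methyl-8-oxo-7-[(triethylsilyl)oxy]octa-1,5-dien-1-yl]-3-[(ethanesulfonyl)methyl]furan-2(5H)-one
Conditions: (COCl)2 (4 equiv), DMSO (8 equiv), CH2Cl2, −78 to −40 °C; Et3N (12 equiv), −78 to −20 °C; used crude at once
Reagents that add atoms: none
Why: Under Swern conditions a primary triethylsilyl ether is converted directly into the aldehyde (silyl transfer to the chlorosulfonium ion, then the usual ylide fragmentation) while the secondary TES and the TBS ether survive, and the low temperature avoids epimerisation at C9.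

Step 15
Reactants: 24 (2R)-2-methylbutanoic acid
Product: 25 (2R)-2-methylbutanoyl chloride
Conditions: (COCl)2 (1.3 equiv), DMF (cat.), CH2Cl2, 0 to 25 °C; distil
Reagents that add atoms: oxalyl chloride, ClC(=O)C(=O)Cl
Why: Acid chloride formation through the chloroiminium (Vilsmeier-type) catalyst; no base is present, so the α-stereocentre is not racemised.

Step 16
Reactants: 23 (5R)-5-[(1E,5Z,7S)-2-({[tert-butyl(dimethyl)silyl]oxy}methyl)-6-methyl-8-oxo-7-[(triethylsilyl)oxy]octa-1,5-dien-1-yl]-3-[(ethanesulfonyl)methyl]furan-2(5H)-one; 25 (2R)-2-methylbutanoyl chloride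
Product: 28 (6R,7S,8S,9S)-15-[(tert-butyldimethylsilyl)oxy]-8-{[(2R)-2-methylbutanoyl]oxy}-9-[(triethylsilyl)oxy]germacra-1(10),4,11(13)-trien-12,6-olide, via acyl iodide 26 (not isolated), via iodoalkyl ester 27 (not isolated)
Conditions: 25 (1.05 equiv), NaI (1.05 equiv), MeCN, 0 °C; add 23 in CH2Cl2, 0 °C, 30 min; then syringe-pump addition over 10 h into chlorobenzene at 100 °C with dilauroyl peroxide (0.3 equiv in portions), final 2 mM, argon sweep
Reagents that add atoms: none
Why: Proposed new method: the aldehyde and acyl iodide 26 give the 1-iodoalkyl ester 27, an alkyl radical (undecyl from the peroxide, then ethyl in the chain) abstracts iodine, the nucleophilic 1-acyloxyalkyl radical at C8 closes the 10-membered ring by adding to C7 of the electron-poor butenolide, and the resulting α-carbonyl radical ejects EtSO2• (which loses SO2 to give the chain-carrying ethyl radical) to leave the exo-methylene lactone; C7 is set by attack anti to the C5 substituent on C6 (trans-lactone) and C8 by a Felkin-type transition state with the C9–O bond anti to the forming bond and H9 facing the acyloxy group (8,9-threo); the closest known reactions are tin-free radical allylation of iodides and xanthates with allyl ethyl sulfones, generation of 1-acyloxyalkyl radicals from aldehydes and acyl iodides by iodine-atom transfer, and radical macrocyclisation onto acrylate-type acceptors.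

Step 17
Reactants: 28 (6R,7S,8S,9S)-15-[(tert-butyldimethylsilyl)oxy]-8-{[(2R)-2-methylbutanoyl]oxy}-9-[(triethylsilyl)oxy]germacra-1(10),4,11(13)-trien-12,6-olide
Product: 30 (6R,7S,8S,9S)-15-[(tert-butyldimethylsilyl)oxy]-8-{[(2R)-2-methylbutanoyl]oxy}-14-oxo-9-[(triethylsilyl)oxy]germacra-1(10),4,11(13)-trien-12,6-olide, via allylic alcohol 29 (not isolated)
Conditions: SeO2 (0.5 equiv), t-BuOOH (3 equiv, decane solution), CH2Cl2, 25 °C; then MnO2 (20 equiv), 25 °C
Reagents that add atoms: selenium dioxide, O=[Se]=O; tert-butyl hydroperoxide, CC(C)(C)OO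
Why: SeO2/t-BuOOH allylic oxidation (ene reaction then [2,3]-sigmatropic shift) occurs on the more electron-rich C1=C10 alkene at the methyl group trans to C2 (C4=C5 carries two allylic C–O bonds and the lactone alkene is electron-poor), as in the known conversion of parthenolide into melampomagnolide B, and MnO2 then oxidises only the new primary allylic alcohol to the enal.

Step 18
Reactants: 30 (6R,7S,8S,9S)-15-[(tert-butyldimethylsilyl)oxy]-8-{[(2R)-2-methylbutanoyl]oxy}-14-oxo-9-[(triethylsilyl)oxy]germacra-1(10),4,11(13)-trien-12,6-olide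
Product: 31 (6R,7S,8S,9S)-9,15-dihydroxy-8-{[(2R)-2-methylbutanoyl]oxy}-14-oxogermacra-1(10),4,11(13)-trien-12,6-olide (target)
Conditions: HF·pyridine, pyridine, THF, 0 to 25 °C
Reagents that add atoms: none
Why: Fluoride-mediated desilylation with buffered HF·pyridine removes the TES and TBS ethers under mildly acidic conditions that avoid acyl migration from O8 to O9 and conjugate addition to the α-methylene lactone.

## Compound list

1 | but-2-yne-1,4-diol | OCC#CCO | starting material
2 | 4-[(tert-butyldimethylsilyl)oxy]but-2-yn-1-ol | OCC#CCO[Si](C)(C)C(C)(C)C | intermediate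
3 | (2Z)-4-[(tert-butyldimethylsilyl)oxy]-3-iodobut-2-en-1-ol | OC/C=C(/CO[Si](C)(C)C(C)(C)C)I | intermediate
4 | (2Z)-4-[(tert-butyldimethylsilyl)oxy]-3-iodobut-2-enal | O=C/C=C(/CO[Si](C)(C)C(C)(C)C)I | intermediate
5 | vinylmagnesium bromide (CH2=CHMgBr) | C=C[Mg]Br | starting material
6 | divinylzinc, (CH2=CH)2Zn | C=C[Zn]C=C | intermediate
7 | (3S,4Z)-6-[(tert-butyldimethylsilyl)oxy]-5-iodohexa-1,4-dien-3-ol | O[C@@H](C=C)/C=C(/CO[Si](C)(C)C(C)(C)C)I | intermediate
8 | 2-(bromomethyl)prop-2-enoic acid | C=C(CBr)C(=O)O | starting material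
9 | sodium ethanesulfinate (EtSO2Na) | CCS(=O)[O-].[Na+] | starting material
10 | 2-[(ethanesulfonyl)methyl]prop-2-enoic acid | C=C(CS(=O)(=O)CC)C(=O)O | intermediate
11 | (3S,4Z)-6-[(tert-butyldimethylsilyl)oxy]-5-iodohexa-1,4-dien-3-yl 2-[(ethanesulfonyl)methyl]prop-2-enoate | C=C(CS(=O)(=O)CC)C(=O)O[C@@H](C=C)/C=C(/CO[Si](C)(C)C(C)(C)C)I | intermediate
12 | (5S)-5-[(1Z)-3-[(tert-butyldimethylsilyl)oxy]-2-iodoprop-1-en-1-yl]-3-[(ethanesulfonyl)methyl]furan-2(5H)-one | CCS(=O)(=O)CC1=C[C@@H](/C=C(/CO[Si](C)(C)C(C)(C)C)I)OC1=O | intermediate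
13 | (2S)-but-3-ene-1,2-diol | C=C[C@H](O)CO | starting material
14 | (2S)-1,2-bis[(triethylsilyl)oxy]but-3-ene | C=C[C@H](O[Si](CC)(CC)CC)CO[Si](CC)(CC)CC | intermediate
15 | (3R)-3,4-bis[(triethylsilyl)oxy]butan-2-one | CC(=O)[C@H](O[Si](CC)(CC)CC)CO[Si](CC)(CC)CC | intermediate
16 | 3-bromopropan-1-ol | OCCCBr | starting material
17 | (3-hydroxypropyl)triphenylphosphonium bromide | OCCC[P+](c1ccccc1)(c1ccccc1)c1ccccc1.[Br-] | intermediate
18 | potassium 3-(triphenylphosphoranylidene)propan-1-olate (oxido ylide) | [K+].[O-]CCC=P(c1ccccc1)(c1ccccc1)c1ccccc1 | intermediate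
19 | (3Z,5S)-4-methyl-5,6-bis[(triethylsilyl)oxy]hex-3-en-1-ol | OCC/C=C(/C)[C@H](O[Si](CC)(CC)CC)CO[Si](CC)(CC)CC | intermediate
20 | (3Z,5S)-1-iodo-4-methyl-5,6-bis[(triethylsilyl)oxy]hex-3-ene | ICC/C=C(/C)[C@H](O[Si](CC)(CC)CC)CO[Si](CC)(CC)CC | intermediate
21 | [(3Z,5S)-4-methyl-5,6-bis[(triethylsilyl)oxy]hex-3-en-1-yl]zinc iodide | I[Zn]CC/C=C(/C)[C@H](O[Si](CC)(CC)CC)CO[Si](CC)(CC)CC | intermediate
22 | (5R)-5-[(1E,5Z,7S)-2-({[tert-butyl(dimethyl)silyl]oxy}methyl)-6-methyl-7,8-bis[(triethylsilyl)oxy]octa-1,5-dien-1-yl]-3-[(ethanesulfonyl)methyl]furan-2(5H)-one (butenolide 12 with iodine replaced by C3 of chain 20) | CCS(=O)(=O)CC1=C[C@@H](/C=C(/CO[Si](C)(C)C(C)(C)C)CC/C=C(/C)[C@H](O[Si](CC)(CC)CC)CO[Si](CC)(CC)CC)OC1=O | intermediate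
23 | (5R)-5-[(1E,5Z,7S)-2-({[tert-butyl(dimethyl)silyl]oxy}methyl)-6-methyl-8-oxo-7-[(triethylsilyl)oxy]octa-1,5-dien-1-yl]-3-[(ethanesulfonyl)methyl]furan-2(5H)-one (seco aldehyde) | CCS(=O)(=O)CC1=C[C@@H](/C=C(/CO[Si](C)(C)C(C)(C)C)CC/C=C(/C)[C@H](O[Si](CC)(CC)CC)C=O)OC1=O | intermediate
24 | (2R)-2-methylbutanoic acid | CC[C@@H](C)C(=O)O | starting material
25 | (2R)-2-methylbutanoyl chloride | CC[C@@H](C)C(=O)Cl | intermediate
26 | (2R)-2-methylbutanoyl iodide | CC[C@@H](C)C(=O)I | intermediate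
27 | 1-iodoalkyl (2R)-2-methylbutanoate formed at the aldehyde carbon of 23 (both C8 epimers) | CCS(=O)(=O)CC1=C[C@@H](/C=C(/CO[Si](C)(C)C(C)(C)C)CC/C=C(/C)[C@H](O[Si](CC)(CC)CC)C(I)OC(=O)[C@H](C)CC)OC1=O | intermediate
28 | (6R,7S,8S,9S)-15-[(tert-butyldimethylsilyl)oxy]-8-{[(2R)-2-methylbutanoyl]oxy}-9-[(triethylsilyl)oxy]germacra-1(10),4,11(13)-trien-12,6-olide (C2 cis to C9, C3 cis to C6) | C=C1C(=O)O[C@@H]2/C=C(/CO[Si](C)(C)C(C)(C)C)CC/C=C(/C)[C@H](O[Si](CC)(CC)CC)[C@@H](OC(=O)[C@H](C)CC)[C@@H]12 | intermediate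
29 | 14-hydroxy derivative of 28 | C=C1C(=O)O[C@@H]2/C=C(/CO[Si](C)(C)C(C)(C)C)CC/C=C(/CO)[C@H](O[Si](CC)(CC)CC)[C@@H](OC(=O)[C@H](C)CC)[C@@H]12 | intermediate
30 | 14-oxo derivative of 28 (silyl-protected target) | C=C1C(=O)O[C@@H]2/C=C(/CO[Si](C)(C)C(C)(C)C)CC/C=C(/C=O)[C@H](O[Si](CC)(CC)CC)[C@@H](OC(=O)[C@H](C)CC)[C@@H]12 | intermediate
31 | (6R,7S,8S,9S)-9,15-dihydroxy-8-{[(2R)-2-methylbutanoyl]oxy}-14-oxogermacra-1(10),4,11(13)-trien-12,6-olide | C=C1C(=O)O[C@@H]2/C=C(/CO)CC/C=C(/C=O)[C@H](O)[C@@H](OC(=O)[C@H](C)CC)[C@@H]12 | target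

## Step count and risks

Total step count: 18. Longest linear sequence: 11 steps (1, 2, 3, 4, 6, 7, 13, 14, 16, 17, 18).

The three steps most likely to fail:

**Step 16 (radical ring closure).** The 10-membered closure competes with 1,5-hydrogen transfer from the allylic C2–H to the C8 radical and with oligomerisation. The C7/C8 outcome rests on a transition-state argument, not on precedent. The acyl iodide may also attack the silyl ethers. The fallback makes the C7–C8 bond between two fragments, where a high acceptor concentration outruns hydrogen transfer, and closes the ring at C3–C4 instead. It sets out from alcohol 19 and comes back at macrocycle 28. CBr4/PPh3 converts 19 into (3Z,5S)-1-bromo-4-methyl-5,6-bis[(triethylsilyl)oxy]hex-3-ene F6. Direct Swern oxidation of its primary silyl ether gives (2S,3Z)-6-bromo-3-methyl-2-[(triethylsilyl)oxy]hex-3-enal F7. With acyl iodide 26 (from 25 and NaI) this gives the 1-iodoalkyl (2R)-2-methylbutanoate F8, which is added at 0.3 M (dilauroyl peroxide, chlorobenzene, 100 °C) to butenolide 12 (2 equiv) to give the seco bromide F9. The primary bromide is inert to the ethyl radical chain. An intramolecular nickel-catalysed reductive coupling of the vinyl iodide with the primary bromide (NiBr2(diglyme), 4,4′-di-tert-butyl-2,2′-bipyridine, Mn powder, DMA, 2 mM) then gives 28.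

**Step 4 (enantioselective vinylation).** The parent vinyl group and a β-iodo enal are demanding for catalytic alkenylzinc addition, so the enantiomeric excess may be low. A poor value passes into diastereomers after step 13. The fallback sets the centre by reagent-controlled reduction and not by C–C bond formation. It sets out from enal 4 and comes back at dienol 7. Vinylmagnesium bromide 5 (THF, −78 °C) gives racemic (4Z)-6-[(tert-butyldimethylsilyl)oxy]-5-iodohexa-1,4-dien-3-ol F1. MnO2 gives (4Z)-6-[(tert-butyldimethylsilyl)oxy]-5-iodohexa-1,4-dien-3-one F2. Reduction with (R)-Me-CBS oxazaborolidine and BH3·SMe2 (the iodoalkenyl group as the large substituent) returns 7.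

**Step 13 (Negishi union).** Zerovalent palladium could ionise the allylic sulfone or the allylic lactone C–O bond of 12, and the organozinc could deprotonate the butenolide γ-position. The fallback forms the C3–C4 bond before the butenolide exists. It sets out from alkylzinc iodide 21 and enal 4 and comes back at 22. Negishi coupling of 21 with 4 (Pd(OAc)2, SPhos, THF) gives (2E,6Z,8S)-3-({[tert-butyl(dimethyl)silyl]oxy}methyl)-7-methyl-8,9-bis[(triethylsilyl)oxy]nona-2,6-dienal F3. Vinylation with divinylzinc 6 and (−)-MIB as in step 4 gives (3S,4E,8Z,10S)-5-({[tert-butyl(dimethyl)silyl]oxy}methyl)-9-methyl-10,11-bis[(triethylsilyl)oxy]undeca-1,4,8-trien-3-ol F4. DCC/DMAP esterification with acid 10 gives its 2-[(ethanesulfonyl)methyl]prop-2-enoate F5. Ring-closing metathesis with the second-generation Grubbs catalyst then gives 22.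

Further compounds

F1 | step 4 | racemic (4Z)-6-[(tert-butyldimethylsilyl)oxy]-5-iodohexa-1,4-dien-3-ol | OC(C=C)/C=C(/CO[Si](C)(C)C(C)(C)C)I
F2 | step 4 | (4Z)-6-[(tert-butyldimethylsilyl)oxy]-5-iodohexa-1,4-dien-3-one | O=C(C=C)/C=C(/CO[Si](C)(C)C(C)(C)C)I
F3 | step 13 | (2E,6Z,8S)-3-({[tert-butyl(dimethyl)silyl]oxy}methyl)-7-methyl-8,9-bis[(triethylsilyl)oxy]nona-2,6-dienal | O=C/C=C(/CO[Si](C)(C)C(C)(C)C)CC/C=C(/C)[C@H](O[Si](CC)(CC)CC)CO[Si](CC)(CC)CC
F4 | step 13 | (3S,4E,8Z,10S)-5-({[tert-butyl(dimethyl)silyl]oxy}methyl)-9-methyl-10,11-bis[(triethylsilyl)oxy]undeca-1,4,8-trien-3-ol | O[C@@H](C=C)/C=C(/CO[Si](C)(C)C(C)(C)C)CC/C=C(/C)[C@H](O[Si](CC)(CC)CC)CO[Si](CC)(CC)CC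
F5 | step 13 | 2-[(ethanesulfonyl)methyl]prop-2-enoate of F4 | C=C(CS(=O)(=O)CC)C(=O)O[C@@H](C=C)/C=C(/CO[Si](C)(C)C(C)(C)C)CC/C=C(/C)[C@H](O[Si](CC)(CC)CC)CO[Si](CC)(CC)CC
F6 | step 16 | (3Z,5S)-1-bromo-4-methyl-5,6-bis[(triethylsilyl)oxy]hex-3-ene | BrCC/C=C(/C)[C@H](O[Si](CC)(CC)CC)CO[Si](CC)(CC)CC
F7 | step 16 | (2S,3Z)-6-bromo-3-methyl-2-[(triethylsilyl)oxy]hex-3-enal | BrCC/C=C(/C)[C@H](O[Si](CC)(CC)CC)C=O
F8 | step 16 | 1-iodoalkyl (2R)-2-methylbutanoate formed at the aldehyde carbon of F7 (both epimers) | BrCC/C=C(/C)[C@H](O[Si](CC)(CC)CC)C(I)OC(=O)[C@H](C)CC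
F9 | step 16 | seco bromide: macrocycle 28 opened between C3 and C4, with iodine on C4 and bromine on C3 | BrCC/C=C(/C)[C@H](O[Si](CC)(CC)CC)[C@@H](OC(=O)[C@H](C)CC)[C@H]1C(=C)C(=O)O[C@@H]1/C=C(/CO[Si](C)(C)C(C)(C)C)I
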